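Assumption: the C4 configuration of the catechin-derived 2-ethoxyethyl ethers 14 and 15 is drawn as 4β (alcohol entering anti to the 2-aryl group); it has no bearing on the route, because this centre becomes planar again in step 12.

## Structural features

The target is a linear B-type procyanidin tetramer of four 2-(3,4-dihydroxyphenyl)chromane-3,5,7-triol units: unit 1 is (+)-catechin (2R,3S, 2,3-trans) and units 2, 3 and 4 are (−)-epicatechin (2R,3R, 2,3-cis). The units are held together only by C4–aryl single bonds: C4 of unit 1 (α) to C6 of ring A of unit 2, C4 of unit 2 (β) to C8 of unit 3, and C4 of unit 3 (β) to C8 of unit 4, whose own C4 is a methylene. Of the eleven stereocentres, the eight at C2 and C3 come as contiguous pairs with the two monomers, whereas the three at C4 of units 1 to 3, each next to C3 and trans to its oxygen, have to be created. The free phenols and catechols oxidise easily and allow C2 epimerisation in base, and every interflavan bond is a reversible Friedel–Crafts bond that strong acid reopens, so the phenols are carried as benzyl ethers and the last step is neutral and reductive. The real difficulty is that each interflavan bond is made by capture of a C4 benzylic cation by a phloroglucinol-type ring, and the product carries rings as nucleophilic as the reactant. Chain length, site (C8 or C6) and face at C4 must therefore all be controlled, and the 4→6 bond between units 1 and 2 runs against the innate C8 preference. The key step exploits the two axial 3-hydroxyls of units 3 and 4, which flank the C4(unit 3)–C8(unit 4) bond: bridged by a nine-carbon diacyl chain, they turn this bond formation into the closure of an 18-membered ring in which the cation meets exactly one ring A.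

## Logic of the disconnections

18 ⇒ 17. The seventeen O–benzyl bonds and the two C8–Br bonds (units 1 and 2) are cut. All phenols are thereby masked against oxidation and base, and the two most nucleophilic ring A positions of the electrophilic half are capped. The forward step must be a single hydrogenolysis that removes benzyl and bromine without touching the C4–aryl bonds.

17 ⇒ 16 + 9. The C4(unit 2)–C8(unit 3) bond is cut. This halves the molecule into two dimers that each contain one interflavan bond. The forward step must ionise C4 of unit 2 of 16 with an activator that leaves the rest alone, and the cation must be taken by C8 of unit 3 of 9 on the β face. The bromine caps of 16 make self-condensation slow, so 9 need not be used in large excess.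

9 ⇒ 8. The two 3-hydroxyls are re-joined as esters of one diacid chain. This adds no skeletal complexity but makes the dimer a macrocycle, which is what the key step forms. The forward demand is only an ester cleavage that spares benzyl ethers and the interflavan bond.

8 ⇒ 7. The C4(unit 3)–C8(unit 4) bond is cut and the 18-membered ring opens. The gain is a diester of two monomer-derived flavans in which electrophile and nucleophile are present 1:1 by construction. The forward step needs β-face attack at C4, C8 rather than C6 of unit 4, and ring closure rather than chain growth. 7 carries the 2-ethoxyethyl ether as leaving group and benzyl ethers only. Its assembly is arranged so that the diacid goes first onto the robust unit and the acid-labile unit is joined last, and 7 is added slowly to the catalyst. Ring A of unit 3 is left uncapped on purpose, because its C8 is the nucleophile of the later 2+2 coupling.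

7 ⇒ 6 + 4, 6 ⇒ 3 + 5, 4 ⇒ 3, 3 ⇒ 1 + 2. The two ester C–O bonds, the C4–O bond and the four phenolic O–benzyl bonds are cut in turn. Both halves of 7 thus come from the same monomer ether 3, and all four stereocentres at C2 and C3 come from 1. The forward steps need selective phenol alkylation with four equivalents of 2, mono-acylation of a diacid, and a C4 oxidation that gives the 3,4-trans ether.

16 ⇒ 15 + 11. The C4(unit 1)–C6(unit 2) bond is cut at the dimer stage, the only stage where C6 can be made the sole free ring A carbon of the nucleophile. The forward step must ionise the oxygen leaving group of 15 while the sulfur leaving group of 11 stays inert, and the cation must be attacked at a doubly flanked C6 from the α face.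

11 ⇒ 10 ⇒ 4. The C4–S bond and then the C8–Br bond are cut, so the unit 2 building block branches off from the intermediate 4 already made for unit 3. The forward demands are C8-selective bromination and a Lewis-acid exchange of oxygen for sulfur at C4.

15 ⇒ 14 ⇒ 13 ⇒ 12 + 2. The C8–Br bond, the C4–O bond and five O–benzyl bonds are cut. Unit 1 comes from 12 with its two stereocentres and takes up five equivalents of 2. The O3 benzyl ether is there to shield the β face in the coupling and costs no extra step.

## Other disconnections considered

Alternative 1: The cut is the C4–C4a bond of unit 2, with unit 1 already on the carbon between the two benzyloxy groups of a 3,5-dibenzyloxyphenyl ether. The open-chain precursor is aldehyde A1. The forward step is a BF3·OEt2-promoted intramolecular Friedel–Crafts hydroxyalkylation that closes ring C of unit 2, followed in the same flask by ionisation of the new benzylic alcohol and capture by 2-ethoxyethanol to give A2.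
- In its favour: the two carbons ortho to the ether oxygen are equivalent, so the 4→6 attachment of unit 1 follows from symmetry and not from a blocked C8, and the leaving group on unit 2 arises in the ring closure itself. On these two points the alternative is the better of the two, since the chosen plan needs a bromine, a sulfide and two different activators (steps 7, 8, 12 and 13) to arrive at the same kind of electrophile.
- Against it here: unit 2 is no longer taken from 1. C3 would have to come from the chiral pool and C2 from a stereocontrolled aryl ether formation. The α-benzyloxy aldehyde of A1 can epimerise at C3, and the benzylic aryl ether carbon can ionise under BF3·OEt2. Placing unit 1 on the symmetric arene beforehand is itself a cationic substitution with a site question. A2 carries no bromine, so in the 2+2 coupling with 9 its own rings A (C8 of unit 2, C8 and C6 of unit 1) would compete for the cation and an excess of 9 would be needed.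
- Comparison: structurally the end game is the same, and the alternative concerns the half of the molecule that step 5 does not touch, so it competes with steps 7 to 12 and not with the key step. Mechanistically the two are equal, both being arene captures of oxygen-stabilised cations. In step economy the de novo chain should cost more than the six steps 7 to 12.

Alternative 2: The cut is the C2–C3 bond of unit 1, made as an enol-ether double bond. The precursor is the cyclic sulfone A3, in which O1, C2, sulfur, C3, C4, C4a and C8a form a seven-membered ring. The forward step is a Ramberg–Bäcklund reaction (KOH, CBr2F2 on alumina): α-halogenation, closure to an episulfone and loss of SO2 would give the flav-2-ene A4.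
- In its favour: the C4(unit 1)–C6(unit 2) bond and the C4 configuration exist before the step, so no cation is ever formed at C4 of unit 1. Neither over-extension nor face selection at a hindered C6 arises, and on this point the alternative is the better. The ring contraction is unimolecular. A later hydroboration–oxidation of A4 would add H at C2 and OH at C3 syn, anti to the C4 aryl group, which is the 2,3-trans-3,4-trans pattern of unit 1.
- Against it here: the step would run on a fully assembled tetramer with many benzyl ethers under strongly basic, halogenating conditions, and the acid-labile enol ether A4 would then have to survive further handling. The diarylmethine C4 would have to be made enantioselectively by other means, and the two native stereocentres of 12 would be discarded and rebuilt under substrate control. CBr2F2 is an ozone-depleting reagent of restricted availability.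
- Comparison: structurally the chosen plan is convergent and ends with one coupling and one hydrogenolysis, whereas this one places ring construction and two stereocentres at the very end. Mechanistically it exchanges a cationic coupling for carbanion chemistry, which removes the over-extension problem but adds base sensitivity. In step economy, building the sulfone ring would be clearly longer than steps 9 to 12.

Alternative 3: The cut is the C4–C4a bond of unit 3. The precursor is the trans-epoxide A5, in which C4 already carries C8 of unit 4. The forward step is a BF3·OEt2-promoted epoxide–arene cyclisation at low temperature: an ortho carbon of the 3,5-dibenzyloxyphenyl ether would attack the benzylic epoxide carbon with inversion (6-endo opening) to close ring C and give A6.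
- In its favour: the C4–C8 bond exists before the key step, so there is no C8-against-C6 question and no competition between ring closure and chain growth, hence no need for dilution. On site selectivity and on concentration the alternative is the equal or the better of step 5. The 3,4-trans relation would follow from stereospecific anti opening, which is equal to the substrate control of step 5. A6 has a free 3-hydroxyl on unit 3 and would serve in step 13 as well as 9.
- Against it here: the epoxide carbon is benzylic to a trioxygenated ring, so ionisation to an open cation (loss of stereospecificity) and a 1,2-hydride shift to a ketone (Meinwald rearrangement) would compete with the cyclisation. Unit 3 would be built de novo: the C4 carbon would have to be joined to C8 of unit 4 beforehand, and C2, C3 and C4 set by reagent-controlled asymmetric oxidation instead of being taken from 1.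
- Comparison: structurally both plans deliver the same dimer core. Mechanistically the alternative trades an intramolecular capture of a free cation for an epoxide opening that is stereospecific only if it stays concerted. In step economy the chosen plan reaches 9 in six steps from 1 with both units from the same monomer, which a de novo unit 3 should not match.

Key step: step 5

## Route

Step 1
Reactants: 1 (−)-epicatechin; 2 benzyl bromide (four equivalents are consumed)
Product: 3 5,7,3',4'-tetra-O-benzyl-(−)-epicatechin
Conditions: BnBr (4.4 equiv), K2CO3, DMF, 0 °C to rt, argon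
Reagents that add atoms: benzyl bromide (three further equivalents), BrCc1ccccc1.BrCc1ccccc1.BrCc1ccccc1
Why: Fourfold Williamson ether synthesis, one benzyl bromide per phenol; K2CO3 deprotonates the four phenols but not the secondary 3-hydroxyl, and the mild base under argon avoids C2 epimerisation and oxidation of the free phenols.

Step 2
Reactants: 3 5,7,3',4'-tetra-O-benzyl-(−)-epicatechin
Product: 4 5,7,3',4'-tetra-O-benzyl-4β-(2-ethoxyethoxy)epicatechin (3,4-trans ether bearing a free 3-OH)
Conditions: DDQ (2 equiv), 2-ethoxyethanol (5 equiv), CH2Cl2, rt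
Reagents that add atoms: 2-ethoxyethanol, CCOCCO
Why: DDQ benzylic oxidation; hydride abstraction from C4 gives a cation stabilised by O1 and the 5- and 7-benzyloxy groups, and the alcohol should add on the β face, anti to the 2-aryl group and the axial 3-hydroxyl, to give the 3,4-trans ether.

Step 3
Reactants: 3 5,7,3',4'-tetra-O-benzyl-(−)-epicatechin; 5 azelaic acid
Product: 6 O3 hydrogen azelate of 5,7,3',4'-tetra-O-benzylepicatechin (half-ester bearing a free carboxylic acid)
Conditions: azelaic acid (5 equiv), DCC (1.2 equiv), DMAP (0.2 equiv), THF/CH2Cl2, 0 °C to rt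
Reagents that add atoms: none
Why: Steglich esterification; the fivefold excess of diacid makes the mono-ester the statistical product, and the acid 6 can be separated from unreacted 5 by extraction and from any bis-ester by chromatography.

Step 4
Reactants: 6 O3 hydrogen azelate of 5,7,3',4'-tetra-O-benzylepicatechin; 4 5,7,3',4'-tetra-O-benzyl-4β-(2-ethoxyethoxy)epicatechin
Product: 7 nonanedioate (azelate) diester joining O3 of 5,7,3',4'-tetra-O-benzyl-4β-(2-ethoxyethoxy)epicatechin to O3 of 5,7,3',4'-tetra-O-benzylepicatechin
Conditions: DCC (1.3 equiv), DMAP (0.3 equiv), CH2Cl2, 0 °C to rt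
Reagents that add atoms: none
Why: Steglich esterification; the conditions are neutral to weakly basic, so the acid-labile C4 ether is untouched, and the hindered 3-hydroxyl between the 2-aryl and 4-alkoxy groups is acylated through the acylpyridinium ion.

Step 5
Reactants: 7 nonanedioate (azelate) diester joining O3 of 5,7,3',4'-tetra-O-benzyl-4β-(2-ethoxyethoxy)epicatechin to O3 of 5,7,3',4'-tetra-O-benzylepicatechin
Product: 8 macrocyclic O3,O3'-azelate of octa-O-benzyl epicatechin-(4β→8)-epicatechin (18-membered ring)
Conditions: TMSOTf (0.5 equiv), CH2Cl2, −20 °C, 7 added over 8 h by syringe pump (final about 1 mM); Et3N quench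
Reagents that add atoms: none
Why: TMSOTf silylates the ether oxygen at C4 of unit 3 and the C4–O bond ionises to a benzylic cation stabilised by O1 and the 5- and 7-benzyloxy groups and, on the α face, by the carbonyl oxygen of the C3 ester (a 1,3-dioxolan-2-ylium form). C8 of ring A of the tethered unit 4 attacks this cation and loss of the ring proton regenerates the catalyst and releases 2-ethoxyethanol; this is an intramolecular Friedel–Crafts alkylation, the closest known type being the silyl-triflate-catalysed coupling of two flavan-3-ols joined through a dicarboxylate linker. The ring closes as an 18-membered macrocycle by attack on a planar carbon whose C4–C4a π bond lies outside the new ring (formally 18-exo-trig), which a ring of this size allows without strain. The one new stereocentre, C4 of unit 3, is under substrate control: the axial 3-acyloxy group and the 2-aryl group cover the α face, so the arene should enter on the β face, trans to O3. The step needs three selectivities: face (β), site (C8 and not C6 of unit 4) and ring closure instead of chain growth. The seven-methylene chain is long enough to fold round to the β face, so the tether does not have to override the innate facial preference; C8, flanked by O1 and only one benzyloxy group, is the less hindered and more nucleophilic carbon and leads to the smaller ring (18 against 19 atoms); slow addition keeps 7 dilute, so the single tethered ring A should capture the cation before a ring A of another molecule does.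

Step 6
Reactants: 8 macrocyclic O3,O3'-azelate of octa-O-benzyl epicatechin-(4β→8)-epicatechin
Product: 9 octa-O-benzyl epicatechin-(4β→8)-epicatechin (both 3-OH free)
Conditions: NaOMe (0.5 equiv), MeOH/THF (1:1), 40 °C
Reagents that add atoms: none
Why: Zemplén-type transesterification; methoxide cleaves both secondary alkyl esters, the chain leaves as dimethyl azelate and methoxide is regenerated, while benzyl ethers, the interflavan bond and the C2 centres (no free phenol) are inert to it.

Step 7
Reactants: 4 5,7,3',4'-tetra-O-benzyl-4β-(2-ethoxyethoxy)epicatechin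
Product: 10 8-bromo-5,7,3',4'-tetra-O-benzyl-4β-(2-ethoxyethoxy)epicatechin
Conditions: NBS (1.05 equiv), CH2Cl2, −78 to −20 °C, dark
Reagents that add atoms: N-bromosuccinimide, O=C1CCC(=O)N1Br
Why: Electrophilic aromatic bromination; C8, between O1 and one benzyloxy group, is more accessible than C6, between two benzyloxy groups and near the C4 substituent, and the by-product is succinimide and not HBr, so the C4 ether should survive.

Step 8
Reactants: 10 8-bromo-5,7,3',4'-tetra-O-benzyl-4β-(2-ethoxyethoxy)epicatechin
Product: 11 8-bromo-5,7,3',4'-tetra-O-benzyl-4β-[(2,6-dimethylphenyl)sulfanyl]epicatechin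
Conditions: 2,6-dimethylbenzenethiol (3 equiv), BF3·OEt2 (0.3 equiv), CH2Cl2, −78 to −20 °C
Reagents that add atoms: 2,6-dimethylbenzenethiol, Cc1cccc(C)c1S
Why: Lewis-acid-catalysed exchange at C4 (thiolysis type); BF3 ionises the ether and the thiol, in excess and far more nucleophilic than the brominated ring A, captures the cation on the β face trans to the 3-hydroxyl, and the aryl sulfide formed is not re-ionised by the oxophilic acid.

Step 9
Reactants: 12 (+)-catechin; 2 benzyl bromide (five equivalents are consumed)
Product: 13 3,5,7,3',4'-penta-O-benzyl-(+)-catechin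
Conditions: NaH (6 equiv), BnBr (6 equiv), DMF, −20 °C to rt, argon
Reagents that add atoms: benzyl bromide (four further equivalents), BrCc1ccccc1.BrCc1ccccc1.BrCc1ccccc1.BrCc1ccccc1
Why: Fivefold Williamson ether synthesis, one benzyl bromide per hydroxyl; the phenoxides are alkylated first and the 3-alkoxide last, and the low temperature with BnBr present from the start keeps free phenoxide short-lived, which should suppress C2 epimerisation.

Step 10
Reactants: 13 3,5,7,3',4'-penta-O-benzyl-(+)-catechin
Product: 14 3,5,7,3',4'-penta-O-benzyl-4β-(2-ethoxyethoxy)catechin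
Conditions: DDQ (2 equiv), 2-ethoxyethanol (5 equiv), CH2Cl2, rt
Reagents that add atoms: 2-ethoxyethanol, CCOCCO
Why: DDQ benzylic oxidation as in step 2; the electron-rich flavan C4–H is oxidised far faster than the benzyl ethers, and the configuration at C4 is immaterial because the centre is ionised in step 12.

Step 11
Reactants: 14 3,5,7,3',4'-penta-O-benzyl-4β-(2-ethoxyethoxy)catechin
Product: 15 8-bromo-3,5,7,3',4'-penta-O-benzyl-4β-(2-ethoxyethoxy)catechin
Conditions: NBS (1.05 equiv), CH2Cl2, −78 to −20 °C, dark
Reagents that add atoms: N-bromosuccinimide, O=C1CCC(=O)N1Br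
Why: Electrophilic aromatic bromination at C8 as in step 7; the bromine caps the most nucleophilic carbon of the future electrophile so that it cannot add to its own cation at that site.

Step 12
Reactants: 15 8-bromo-3,5,7,3',4'-penta-O-benzyl-4β-(2-ethoxyethoxy)catechin; 11 8-bromo-5,7,3',4'-tetra-O-benzyl-4β-[(2,6-dimethylphenyl)sulfanyl]epicatechin
Product: 16 8-bromo-penta-O-benzylcatechin-(4α→6)-[8-bromo-5,7,3',4'-tetra-O-benzyl-4β-(2,6-dimethylphenylsulfanyl)epicatechin]
Conditions: 11 (2.5 equiv, excess recovered), TMSOTf (0.3 equiv), CH2Cl2, −78 to −40 °C; Et3N quench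
Reagents that add atoms: none
Why: TMSOTf-catalysed Friedel–Crafts interflavan coupling with orthogonal leaving groups; the silyl triflate ionises the C4 ether of 15 but not the aryl sulfide of 11, whose sulfur is shielded by the two ortho methyl groups, C6 is the only free ring A carbon of 11 so the 4→6 link is forced, and the arene should enter α, anti to the 3β-benzyloxy group, to give the all-trans unit 1.

Step 13
Reactants: 16 8-bromo-penta-O-benzylcatechin-(4α→6)-[8-bromo-5,7,3',4'-tetra-O-benzyl-4β-(2,6-dimethylphenylsulfanyl)epicatechin]; 9 octa-O-benzyl epicatechin-(4β→8)-epicatechin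
Product: 17 heptadeca-O-benzyl-8,8'-dibromo tetramer (3-OH free on the three epicatechin units)
Conditions: 9 (1.5 equiv), AgBF4 (2 equiv), THF, 0 °C, dark, 4 Å molecular sieves; aq. NaHCO3 work-up
Reagents that add atoms: none
Why: Thiophilic activation followed by Friedel–Crafts capture; monovalent silver binds the sulfur and the C4–S bond ionises, the cation is taken by C8 of unit 3 of 9 (the most nucleophilic and least hindered ring A carbon, between O1 and one benzyloxy group) on the β face, anti to the 3α-hydroxyl and the 2-aryl group of unit 2, and the bromine caps on both rings A of 16 leave it no good site for self-condensation.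

Step 14
Reactants: 17 heptadeca-O-benzyl-8,8'-dibromo tetramer
Product: 18 CNP0228086.1
Conditions: H2 (1 atm), Pd(OH)2 on carbon, Et3N (2.2 equiv), THF/MeOH/H2O, rt; filtration under argon, freeze-drying
Reagents that add atoms: none
Why: Catalytic hydrogenolysis; all seventeen benzyl ethers and both aryl C–Br bonds are cleaved in one operation, Et3N takes up the HBr so that no acid reopens the interflavan bonds, and the diaryl-substituted C4 centres and the C2–O1 bonds are too hindered to be cleaved under these conditions.

## Compound list

1 | (−)-epicatechin | Oc1cc(O)c2c(c1)O[C@H](c1ccc(O)c(O)c1)[C@H](O)C2 | starting material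
2 | benzyl bromide | BrCc1ccccc1 | starting material
3 | 5,7,3',4'-tetra-O-benzyl-(−)-epicatechin | c1c(OCc9ccccc9)cc(OCc9ccccc9)c2c1O[C@H](c1ccc(OCc9ccccc9)c(OCc9ccccc9)c1)[C@H](O)C2 | intermediate
4 | 5,7,3',4'-tetra-O-benzyl-4β-(2-ethoxyethoxy)epicatechin | c1c(OCc9ccccc9)cc(OCc9ccccc9)c2c1O[C@H](c1ccc(OCc9ccccc9)c(OCc9ccccc9)c1)[C@H](O)[C@H]2OCCOCC | intermediate
5 | azelaic acid | OC(=O)CCCCCCCC(=O)O | starting material
6 | O3 hydrogen azelate of 5,7,3',4'-tetra-O-benzylepicatechin (free carboxylic acid) | OC(=O)CCCCCCCC(=O)O[C@@H]4Cc5c(OCc9ccccc9)cc(OCc9ccccc9)cc5O[C@@H]4c1ccc(OCc9ccccc9)c(OCc9ccccc9)c1 | intermediate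
7 | azelate diester joining O3 of 5,7,3',4'-tetra-O-benzyl-4β-(2-ethoxyethoxy)epicatechin (unit 3) to O3 of 5,7,3',4'-tetra-O-benzylepicatechin (unit 4), precursor of the key step | c1c(OCc9ccccc9)cc(OCc9ccccc9)c3c1O[C@H](c1ccc(OCc9ccccc9)c(OCc9ccccc9)c1)[C@H](OC(=O)CCCCCCCC(=O)O[C@@H]4Cc5c(OCc9ccccc9)cc(OCc9ccccc9)cc5O[C@@H]4c1ccc(OCc9ccccc9)c(OCc9ccccc9)c1)[C@H]3OCCOCC | intermediate
8 | macrocyclic O3,O3'-azelate of octa-O-benzyl epicatechin-(4β→8)-epicatechin, product of the key step | c1c(OCc9ccccc9)cc(OCc9ccccc9)c3c1O[C@H](c1ccc(OCc9ccccc9)c(OCc9ccccc9)c1)[C@H](OC(=O)CCCCCCCC(=O)O[C@@H]4Cc5c(OCc9ccccc9)cc(OCc9ccccc9)c6c5O[C@@H]4c1ccc(OCc9ccccc9)c(OCc9ccccc9)c1)[C@H]36 | intermediate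
9 | octa-O-benzyl epicatechin-(4β→8)-epicatechin, 3,3'-diol | c1c(OCc9ccccc9)cc(OCc9ccccc9)c3c1O[C@H](c1ccc(OCc9ccccc9)c(OCc9ccccc9)c1)[C@H](O)[C@H]3c1c(OCc9ccccc9)cc(OCc9ccccc9)c3c1O[C@H](c1ccc(OCc9ccccc9)c(OCc9ccccc9)c1)[C@H](O)C3 | intermediate
10 | 8-bromo-5,7,3',4'-tetra-O-benzyl-4β-(2-ethoxyethoxy)epicatechin | Brc1c(OCc9ccccc9)cc(OCc9ccccc9)c2c1O[C@H](c1ccc(OCc9ccccc9)c(OCc9ccccc9)c1)[C@H](O)[C@H]2OCCOCC | intermediate
11 | 8-bromo-5,7,3',4'-tetra-O-benzyl-4β-[(2,6-dimethylphenyl)sulfanyl]epicatechin | Brc1c(OCc9ccccc9)cc(OCc9ccccc9)c2c1O[C@H](c1ccc(OCc9ccccc9)c(OCc9ccccc9)c1)[C@H](O)[C@H]2Sc1c(C)cccc1C | intermediate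
12 | (+)-catechin | Oc1cc(O)c2c(c1)O[C@H](c1ccc(O)c(O)c1)[C@@H](O)C2 | starting material
13 | 3,5,7,3',4'-penta-O-benzyl-(+)-catechin | c1c(OCc9ccccc9)cc(OCc9ccccc9)c2c1O[C@H](c1ccc(OCc9ccccc9)c(OCc9ccccc9)c1)[C@@H](OCc9ccccc9)C2 | intermediate
14 | 3,5,7,3',4'-penta-O-benzyl-4β-(2-ethoxyethoxy)catechin | c1c(OCc9ccccc9)cc(OCc9ccccc9)c2c1O[C@H](c1ccc(OCc9ccccc9)c(OCc9ccccc9)c1)[C@@H](OCc9ccccc9)[C@H]2OCCOCC | intermediate
15 | 8-bromo-3,5,7,3',4'-penta-O-benzyl-4β-(2-ethoxyethoxy)catechin | Brc1c(OCc9ccccc9)cc(OCc9ccccc9)c2c1O[C@H](c1ccc(OCc9ccccc9)c(OCc9ccccc9)c1)[C@@H](OCc9ccccc9)[C@H]2OCCOCC | intermediate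
16 | 8-bromo-penta-O-benzylcatechin-(4α→6)-[8-bromo-5,7,3',4'-tetra-O-benzyl-4β-(2,6-dimethylphenylsulfanyl)epicatechin] | Brc1c(OCc9ccccc9)cc(OCc9ccccc9)c2c1O[C@H](c1ccc(OCc9ccccc9)c(OCc9ccccc9)c1)[C@@H](OCc9ccccc9)[C@@H]2c1c(OCc9ccccc9)c(Br)c2c(c1OCc9ccccc9)[C@H](Sc1c(C)cccc1C)[C@@H](O)[C@@H](c1ccc(OCc9ccccc9)c(OCc9ccccc9)c1)O2 | intermediate
17 | heptadeca-O-benzyl-8,8'-dibromo tetramer (3-OH free on units 2, 3 and 4) | Brc1c(OCc9ccccc9)cc(OCc9ccccc9)c2c1O[C@H](c1ccc(OCc9ccccc9)c(OCc9ccccc9)c1)[C@@H](OCc9ccccc9)[C@@H]2c1c(OCc9ccccc9)c(Br)c2c(c1OCc9ccccc9)[C@H](c1c(OCc9ccccc9)cc(OCc9ccccc9)c3c1O[C@H](c1ccc(OCc9ccccc9)c(OCc9ccccc9)c1)[C@H](O)[C@H]3c1c(OCc9ccccc9)cc(OCc9ccccc9)c3c1O[C@H](c1ccc(OCc9ccccc9)c(OCc9ccccc9)c1)[C@H](O)C3)[C@@H](O)[C@@H](c1ccc(OCc9ccccc9)c(OCc9ccccc9)c1)O2 | intermediate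
18 | CNP0228086.1 | Oc1cc(O)c2c(c1)O[C@H](c1ccc(O)c(O)c1)[C@@H](O)[C@@H]2c1c(O)cc2c(c1O)[C@H](c1c(O)cc(O)c3c1O[C@H](c1ccc(O)c(O)c1)[C@H](O)[C@H]3c1c(O)cc(O)c3c1O[C@H](c1ccc(O)c(O)c1)[C@H](O)C3)[C@@H](O)[C@@H](c1ccc(O)c(O)c1)O2 | target

## Step count and least certain steps

Total: 14 steps. Longest linear sequence: 7 steps (steps 1, 2, 4, 5, 6, 13, 14; the branch through steps 1, 2, 7, 8, 12, 13, 14 is of equal length).

Step 5 (key step). The most likely failures are chain growth between molecules, because ring A of unit 3 of a second molecule is as nucleophilic as the tethered ring A, and delivery of the arene to the α face, because the chain hangs from the α oxygen and an unfavourable folding would bring ring A in cis to O3. Closure at C6 through the 19-membered ring is a lesser risk. The fallback gives up the tether. It sets out from 4, which would be acetylated at O3 (Ac2O, DMAP, pyridine) to 3-O-acetyl-5,7,3',4'-tetra-O-benzyl-4β-(2-ethoxyethoxy)epicatechin F1. TMSOTf-catalysed coupling of F1 with a fourfold excess of 3 in CH2Cl2 at −78 °C, with the participating acetate directing β attack, should give the unit 3 mono-acetate of the octa-O-benzyl dimer F2. Methanolysis with NaOMe then rejoins the route at 9.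

Step 12. The most likely failure is slow attack at the doubly flanked C6 of the brominated ring of 11. The cation of 15 would then be consumed by addition to C6 of another molecule of 15 or by transfer of the arylsulfanyl group through a sulfonium ion. The fallback installs the leaving group of unit 2 after the coupling instead of before. It sets out from 3, which would be brominated with NBS to 8-bromo-5,7,3',4'-tetra-O-benzylepicatechin F3. TMSOTf-catalysed coupling of 15 with an excess of F3 should give the dibromo dimer with a C4 methylene on unit 2, F4. DDQ oxidation of F4 in the presence of 2-ethoxyethanol should give the dibromo dimer with a 4β-(2-ethoxyethoxy) group on unit 2, F5. TMSOTf-catalysed coupling of F5 with 9 rejoins the route at 17, bypassing steps 8, 12 and 13.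

Step 13. The most likely failure is slow silver-assisted ionisation of the hindered aryl sulfide. HBF4 would then build up and reopen interflavan bonds already made, and capture could occur at the C6 positions or the hydroxyl oxygens of 9. The fallback separates ionisation from bond formation. It sets out from 16, which would be hydrolysed with AgBF4 in wet acetone buffered with NaHCO3, where water in large excess is the only nucleophile, to the dibromo dimer with a 4β-hydroxyl on unit 2, F6. TiCl4-promoted condensation of F6 with 9 in CH2Cl2/THF at 0 °C, a Friedel–Crafts coupling of a flavan-3,4-diol derivative, rejoins the route at 17.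

Step 14. The most likely failure is stalling of the hydrogenolysis before all seventeen benzyl ethers are gone, because bromide and traces of sulfur or silver from step 13 deactivate the catalyst. Prolonged exposure then risks reduction of the arene rings and air oxidation of partly deprotected material. The fallback removes the halogen first by a different mechanism. It sets out from 17, which would undergo bromine–lithium exchange with excess n-BuLi in THF at −78 °C and quenching with MeOH to give the bromine-free heptadeca-O-benzyl tetramer F7. Hydrogenolysis of F7 over Pd(OH)2 on carbon without amine rejoins the route at 18.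

## Further compounds

F1 | step 5 | 3-O-acetyl-5,7,3',4'-tetra-O-benzyl-4β-(2-ethoxyethoxy)epicatechin | c1c(OCc9ccccc9)cc(OCc9ccccc9)c2c1O[C@H](c1ccc(OCc9ccccc9)c(OCc9ccccc9)c1)[C@H](OC(C)=O)[C@H]2OCCOCC
F2 | step 5 | octa-O-benzyl epicatechin-(4β→8)-epicatechin, 3-O-acetate on unit 3 | c1c(OCc9ccccc9)cc(OCc9ccccc9)c3c1O[C@H](c1ccc(OCc9ccccc9)c(OCc9ccccc9)c1)[C@H](OC(C)=O)[C@H]3c1c(OCc9ccccc9)cc(OCc9ccccc9)c3c1O[C@H](c1ccc(OCc9ccccc9)c(OCc9ccccc9)c1)[C@H](O)C3
F3 | step 12 | 8-bromo-5,7,3',4'-tetra-O-benzylepicatechin | Brc1c(OCc9ccccc9)cc(OCc9ccccc9)c2c1O[C@H](c1ccc(OCc9ccccc9)c(OCc9ccccc9)c1)[C@H](O)C2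
F4 | step 12 | 8-bromo-penta-O-benzylcatechin-(4α→6)-[8-bromo-5,7,3',4'-tetra-O-benzylepicatechin] | Brc1c(OCc9ccccc9)cc(OCc9ccccc9)c2c1O[C@H](c1ccc(OCc9ccccc9)c(OCc9ccccc9)c1)[C@@H](OCc9ccccc9)[C@@H]2c1c(OCc9ccccc9)c(Br)c2c(c1OCc9ccccc9)C[C@@H](O)[C@@H](c1ccc(OCc9ccccc9)c(OCc9ccccc9)c1)O2
F5 | step 12 | 8-bromo-penta-O-benzylcatechin-(4α→6)-[8-bromo-5,7,3',4'-tetra-O-benzyl-4β-(2-ethoxyethoxy)epicatechin] | Brc1c(OCc9ccccc9)cc(OCc9ccccc9)c2c1O[C@H](c1ccc(OCc9ccccc9)c(OCc9ccccc9)c1)[C@@H](OCc9ccccc9)[C@@H]2c1c(OCc9ccccc9)c(Br)c2c(c1OCc9ccccc9)[C@H](OCCOCC)[C@@H](O)[C@@H](c1ccc(OCc9ccccc9)c(OCc9ccccc9)c1)O2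
F6 | step 13 | 8-bromo-penta-O-benzylcatechin-(4α→6)-[8-bromo-5,7,3',4'-tetra-O-benzyl-4β-hydroxyepicatechin] | Brc1c(OCc9ccccc9)cc(OCc9ccccc9)c2c1O[C@H](c1ccc(OCc9ccccc9)c(OCc9ccccc9)c1)[C@@H](OCc9ccccc9)[C@@H]2c1c(OCc9ccccc9)c(Br)c2c(c1OCc9ccccc9)[C@H](O)[C@@H](O)[C@@H](c1ccc(OCc9ccccc9)c(OCc9ccccc9)c1)O2
F7 | step 14 | heptadeca-O-benzyl tetramer without bromine | c1c(OCc9ccccc9)cc(OCc9ccccc9)c2c1O[C@H](c1ccc(OCc9ccccc9)c(OCc9ccccc9)c1)[C@@H](OCc9ccccc9)[C@@H]2c1c(OCc9ccccc9)cc2c(c1OCc9ccccc9)[C@H](c1c(OCc9ccccc9)cc(OCc9ccccc9)c3c1O[C@H](c1ccc(OCc9ccccc9)c(OCc9ccccc9)c1)[C@H](O)[C@H]3c1c(OCc9ccccc9)cc(OCc9ccccc9)c3c1O[C@H](c1ccc(OCc9ccccc9)c(OCc9ccccc9)c1)[C@H](O)C3)[C@@H](O)[C@@H](c1ccc(OCc9ccccc9)c(OCc9ccccc9)c1)O2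
A1 | alternative 1 | open-chain aldehyde: 2-benzyloxy-3-aryl-3-aryloxypropanal whose 3,5-dibenzyloxyphenyl ether carries penta-O-benzyl unit 1 at the carbon between the benzyloxy groups | c9ccccc9COc1cc(OCc9ccccc9)c2c(c1)O[C@H](c1ccc(OCc9ccccc9)c(OCc9ccccc9)c1)[C@@H](OCc9ccccc9)[C@@H]2c1c(OCc9ccccc9)cc(O[C@H](c2ccc(OCc9ccccc9)c(OCc9ccccc9)c2)[C@H](OCc9ccccc9)C=O)cc1OCc9ccccc9
A2 | alternative 1 | perbenzylated unit 1–unit 2 dimer with a 4β-(2-ethoxyethoxy) group on unit 2 | c9ccccc9COc1cc(OCc9ccccc9)c2c(c1)O[C@H](c1ccc(OCc9ccccc9)c(OCc9ccccc9)c1)[C@@H](OCc9ccccc9)[C@@H]2c1c(OCc9ccccc9)cc2c(c1OCc9ccccc9)[C@H](OCCOCC)[C@@H](OCc9ccccc9)[C@@H](c1ccc(OCc9ccccc9)c(OCc9ccccc9)c1)O2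
A3 | alternative 2 | protected tetramer with a seven-membered cyclic sulfone (benzoxathiepine S,S-dioxide, either configuration at the O,S-substituted carbon) in place of ring C of unit 1 | c9ccccc9COc1cc(OCc9ccccc9)c2c(c1)OC(c1ccc(OCc9ccccc9)c(OCc9ccccc9)c1)S(=O)(=O)C[C@@H]2c1c(OCc9ccccc9)c(Br)c2c(c1OCc9ccccc9)[C@H](c1c(OCc9ccccc9)cc(OCc9ccccc9)c3c1O[C@H](c1ccc(OCc9ccccc9)c(OCc9ccccc9)c1)[C@H](OCc9ccccc9)[C@H]3c1c(OCc9ccccc9)cc(OCc9ccccc9)c3c1O[C@H](c1ccc(OCc9ccccc9)c(OCc9ccccc9)c1)[C@H](OCc9ccccc9)C3)[C@@H](OCc9ccccc9)[C@@H](c1ccc(OCc9ccccc9)c(OCc9ccccc9)c1)O2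
A4 | alternative 2 | protected tetramer with unit 1 as a 4-aryl-4H-chromene (flav-2-ene) | c9ccccc9COc1cc(OCc9ccccc9)c2c(c1)OC(c1ccc(OCc9ccccc9)c(OCc9ccccc9)c1)=C[C@@H]2c1c(OCc9ccccc9)c(Br)c2c(c1OCc9ccccc9)[C@H](c1c(OCc9ccccc9)cc(OCc9ccccc9)c3c1O[C@H](c1ccc(OCc9ccccc9)c(OCc9ccccc9)c1)[C@H](OCc9ccccc9)[C@H]3c1c(OCc9ccccc9)cc(OCc9ccccc9)c3c1O[C@H](c1ccc(OCc9ccccc9)c(OCc9ccccc9)c1)[C@H](OCc9ccccc9)C3)[C@@H](OCc9ccccc9)[C@@H](c1ccc(OCc9ccccc9)c(OCc9ccccc9)c1)O2
A5 | alternative 3 | trans-epoxide: 3,5-dibenzyloxyphenyl ether of a 1-aryl-2,3-epoxypropan-1-ol whose C3 carries C8 of penta-O-benzyl unit 4 | c1c(OCc9ccccc9)cc(OCc9ccccc9)cc1O[C@H](c1ccc(OCc9ccccc9)c(OCc9ccccc9)c1)[C@@H]4O[C@H]4c1c(OCc9ccccc9)cc(OCc9ccccc9)c3c1O[C@H](c1ccc(OCc9ccccc9)c(OCc9ccccc9)c1)[C@H](OCc9ccccc9)C3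
A6 | alternative 3 | benzylated unit 3–unit 4 dimer with a free 3-hydroxyl on unit 3 | c1c(OCc9ccccc9)cc(OCc9ccccc9)c3c1O[C@H](c1ccc(OCc9ccccc9)c(OCc9ccccc9)c1)[C@H](O)[C@H]3c1c(OCc9ccccc9)cc(OCc9ccccc9)c3c1O[C@H](c1ccc(OCc9ccccc9)c(OCc9ccccc9)c1)[C@H](OCc9ccccc9)C3
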